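**Retrosynthetic overview**
- Key disconnection is the lactone C6–O bond: a catalytic enantioselective bromolactonisation of an achiral trienoic acid builds ring B (the butenolide) and sets C6, the only stereocentre set by a catalyst.
- C7–C8: Barbier allylation of a stannyl aldehyde with the 3-(bromomethyl)butenolide; C6 relays its configuration to C7 and C8 and the α-methylene lactone appears.
- The C2 carbonyl is carbon monoxide: ring A (the ten-membered carbocycle) is closed last by a carbonylative allyl–allyl coupling that forms C1–C2 and C2–C3.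
- Two identical CH2OAc groups on C4 remove any alkene-geometry issue until the ring closure, where one becomes C3 and the other stays as C15–OAc.
- Ring order: ring B first, ring A last; the trienoic acid comes from 1,3-diacetoxyacetone by two Wittig reactions.

Assumption: atom labels follow germacrane numbering (ring C1–C10, lactone carbons C11–C13, exocyclic methylene C14, acetoxymethyl C15); the target is (6R,7R,8S), with C3 and C6 trans across C4=C5 (Z by CIP).

**Step 1**
Reactants: 1 2-oxopropane-1,3-diyl diacetate (1,3-diacetoxyacetone); 2 (triphenyl-λ5-phosphanylidene)acetaldehyde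
Product: 3 4-acetoxy-3-(acetoxymethyl)but-2-enal
Conditions: toluene, 90 °C, 1 in excess (1.5 equiv)
Reagents that add atoms: none
Why: Wittig olefination of a ketone activated by two α-acyloxy groups with a stabilised formyl ylide; the two CH2OAc groups are identical so no alkene isomer can form, and excess ketone limits a second olefination of the less reactive conjugated enal.

**Step 2**
Reactants: 3 4-acetoxy-3-(acetoxymethyl)but-2-enal; 4 2-(bromomethyl)prop-2-enoic acid
Product: 7 (3E)-7-acetoxy-6-(acetoxymethyl)-2-methylidenehepta-3,5-dienoic acid, via phosphonium bromide 5 (not isolated), via ylide carboxylate 6 (not isolated)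
Conditions: PPh3, THF, 20 °C; NaN(SiMe3)2 (2.0 equiv), −78 °C; then 3, −78 to 0 °C; 1 M HCl work-up; used promptly
Reagents that add atoms: none
Why: Vinylogous Wittig reaction of the allylic ylide formed by SN2′ addition of PPh3 to the bromide and double deprotonation; the carboxylate stops the acrylate from acting as a Michael acceptor and the E diene is expected, any Z isomer being removed on silica.

**Step 3**
Reactants: 7 (3E)-7-acetoxy-6-(acetoxymethyl)-2-methylidenehepta-3,5-dienoic acid
Product: 9 (5R)-5-[3-acetoxy-2-(acetoxymethyl)prop-1-en-1-yl]-3-(bromomethyl)furan-2(5H)-one, via bromo methylidene lactone 8 (not isolated)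
Conditions: NBS (1.05 equiv), (DHQD)2PHAL or (DHQ)2PHAL (10 mol%, pseudoenantiomer chosen for the 5R configuration of 9), CHCl3/toluene 1:1, −40 °C; 1 M HCl wash; then Bu4NBr (10 mol%), acetone, 20 °C
Reagents that add atoms: N-bromosuccinimide, O=C1CCC(=O)N1Br
Why: Proposed new method: the dimeric cinchona alkaloid holds the acid as an ion pair and passes Br+ from NBS to C3 of the E alkene while the carboxylate oxygen adds anti at C4 in a 5-endo closure, favoured because the developing cation is an allyl cation stabilised by the bis(acetoxymethyl)vinyl group, so the C–O bond and the stereocentre (future C6) form together; the secondary allylic bromide 8 then shifts by bromide SN2′ attack to the conjugated primary bromide 9 without touching that centre; the closest known reactions are catalytic enantioselective 5-endo bromolactonisation of 4-aryl-but-3-enoic acids and 1,4-bromolactonisation of conjugated enynes.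

**Step 4**
Reactants: 10 3-methylbut-3-en-1-ol
Product: 12 3-[(tributylstannyl)methyl]but-3-en-1-ol, via dilithium dianion 11 (not isolated)
Conditions: n-BuLi (2.2 equiv), TMEDA, Et2O/hexane, 0 to 20 °C; then Bu3SnCl, −78 to 20 °C; H2O
Reagents that add atoms: tributyltin chloride (Bu3SnCl), CCCC[Sn](Cl)(CCCC)CCCC
Why: Alkoxide-directed allylic lithiation of isoprenol gives a dianion that is stannylated on carbon; any O–Sn bond is cleaved on aqueous work-up.

**Step 5**
Reactants: 12 3-[(tributylstannyl)methyl]but-3-en-1-ol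
Product: 13 3-[(tributylstannyl)methyl]but-3-enal
Conditions: Dess–Martin periodinane, pyridine, CH2Cl2, 0 °C; used at once
Reagents that add atoms: none
Why: Buffered Dess–Martin oxidation gives the β,γ-unsaturated aldehyde without alkene migration or loss of tin.

**Step 6**
Reactants: 9 (5R)-5-[3-acetoxy-2-(acetoxymethyl)prop-1-en-1-yl]-3-(bromomethyl)furan-2(5H)-one; 13 3-[(tributylstannyl)methyl]but-3-enal
Product: 15 (4R,5R)-5-[3-acetoxy-2-(acetoxymethyl)prop-1-en-1-yl]-4-{(1S)-1-hydroxy-3-[(tributylstannyl)methyl]but-3-en-1-yl}-3-methylideneoxolan-2-one, via allylzinc bromide 14 (not isolated)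
Conditions: Zn dust, THF/sat. aq. NH4Cl 4:1, 0 °C
Reagents that add atoms: none
Why: Barbier allylation in which the allylzinc adds through its ring carbon (SE2′) via a chair Zimmerman–Traxler transition state; the aldehyde attacks the butenolide face opposite the C6 side chain (C7 trans to it) and the ring-locked E allyl geometry gives the anti relation that is 8S, while the α-methylene lactone is unveiled.

**Step 7**
Reactants: 15 the hydroxy lactone from step 6
Product: 16 (1S)-1-{(2R,3R)-2-[3-acetoxy-2-(acetoxymethyl)prop-1-en-1-yl]-4-methylidene-5-oxooxolan-3-yl}-3-[(tributylstannyl)methyl]but-3-en-1-yl acetate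
Conditions: Ac2O, pyridine, DMAP (cat.), CH2Cl2, 0 °C
Reagents that add atoms: acetic anhydride, CC(=O)OC(C)=O
Why: DMAP-catalysed acetylation of the secondary alcohol, done at once so the free C8 hydroxyl cannot translactonise.

**Step 8**
Reactants: 16 the stannyl triacetate from step 7
Product: 17 target, (6R,7R,8S)-8,15-diacetoxy-2-oxogermacra-4,10(14),11(13)-trien-12,6-olide
Conditions: Pd2(dba)3 (5 mol%), AsPh3 (20 mol%), LiCl (2 equiv), CO (3 bar), THF, 50 °C, syringe-pump addition to 2 mM
Reagents that add atoms: carbon monoxide, [C-]#[O+]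
Why: Proposed new method: zerovalent palladium ionises either primary allylic acetate, the π-allyl settles in the syn form that puts C6 cis to the remaining CH2OAc, CO inserts at the CH2 terminus, and the acylpalladium is captured by the tethered 2-substituted allylstannane (both termini CH2, so no regiochemical issue) before reductive elimination closes the ten-membered ring as the bis-β,γ-unsaturated ketone and fixes the C4=C5 geometry; the closest known reactions are the intermolecular carbonylative Stille synthesis of diallyl ketones from allyl halides, CO and allylstannanes, and carbonylative Stille macrocyclisations.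

**Compound list**
1 | 2-oxopropane-1,3-diyl diacetate | CC(=O)OCC(=O)COC(C)=O | starting material
2 | (triphenyl-λ5-phosphanylidene)acetaldehyde | O=CC=P(c1ccccc1)(c1ccccc1)c1ccccc1 | starting material
3 | 4-acetoxy-3-(acetoxymethyl)but-2-enal | CC(=O)OCC(=CC=O)COC(C)=O | intermediate
4 | 2-(bromomethyl)prop-2-enoic acid | C=C(CBr)C(=O)O | starting material
5 | (2-carboxyprop-2-en-1-yl)triphenylphosphonium bromide (not isolated) | [Br-].OC(=O)C(=C)C[P+](c1ccccc1)(c1ccccc1)c1ccccc1 | intermediate
6 | sodium 2-[(triphenyl-λ5-phosphanylidene)methyl]prop-2-enoate (not isolated) | [Na+].[O-]C(=O)C(=C)C=P(c1ccccc1)(c1ccccc1)c1ccccc1 | intermediate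
7 | (3E)-7-acetoxy-6-(acetoxymethyl)-2-methylidenehepta-3,5-dienoic acid | C=C(C(=O)O)/C=C/C=C(COC(C)=O)COC(C)=O | intermediate
8 | (4S,5R)-5-[3-acetoxy-2-(acetoxymethyl)prop-1-en-1-yl]-4-bromo-3-methylideneoxolan-2-one, Br trans to the side chain (not isolated) | CC(=O)OCC(COC(C)=O)=C[C@H]1OC(=O)C(=C)[C@@H]1Br | intermediate
9 | (5R)-5-[3-acetoxy-2-(acetoxymethyl)prop-1-en-1-yl]-3-(bromomethyl)furan-2(5H)-one | CC(=O)OCC(COC(C)=O)=C[C@H]1OC(=O)C(CBr)=C1 | intermediate
10 | 3-methylbut-3-en-1-ol (isoprenol) | CC(=C)CCO | starting material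
11 | dilithium dianion of 10, lithiated on O and on the methyl carbon (not isolated) | [Li]CC(=C)CCO[Li] | intermediate
12 | 3-[(tributylstannyl)methyl]but-3-en-1-ol | C=C(CCO)C[Sn](CCCC)(CCCC)CCCC | intermediate
13 | 3-[(tributylstannyl)methyl]but-3-enal | O=CCC(=C)C[Sn](CCCC)(CCCC)CCCC | intermediate
14 | {[(5R)-5-[3-acetoxy-2-(acetoxymethyl)prop-1-en-1-yl]-2-oxo-2,5-dihydrofuran-3-yl]methyl}zinc bromide (not isolated) | CC(=O)OCC(COC(C)=O)=C[C@H]1OC(=O)C(C[Zn]Br)=C1 | intermediate
15 | (4R,5R)-5-[3-acetoxy-2-(acetoxymethyl)prop-1-en-1-yl]-4-{(1S)-1-hydroxy-3-[(tributylstannyl)methyl]but-3-en-1-yl}-3-methylideneoxolan-2-one | CC(=O)OCC(COC(C)=O)=C[C@H]1OC(=O)C(=C)[C@@H]1[C@@H](O)CC(=C)C[Sn](CCCC)(CCCC)CCCC | intermediate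
16 | (1S)-1-{(2R,3R)-2-[3-acetoxy-2-(acetoxymethyl)prop-1-en-1-yl]-4-methylidene-5-oxooxolan-3-yl}-3-[(tributylstannyl)methyl]but-3-en-1-yl acetate | CC(=O)OCC(COC(C)=O)=C[C@H]1OC(=O)C(=C)[C@@H]1[C@@H](OC(C)=O)CC(=C)C[Sn](CCCC)(CCCC)CCCC | intermediate
17 | (6R,7R,8S)-8,15-diacetoxy-2-oxogermacra-4,10(14),11(13)-trien-12,6-olide, C4=C5 Z by CIP with C3 and C6 trans (CNP0183179.1) | C=C1CC(=O)C/C(COC(C)=O)=C/[C@H]2OC(=O)C(=C)[C@@H]2[C@@H](OC(C)=O)C1 | target

**Step count**
Total steps: 8. Longest linear sequence: 6 (steps 1, 2, 3, 6, 7, 8); steps 4 and 5 make the side fragment.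

**Three steps most likely to fail**

Step 8 (new carbonylative ring closure). Risks are direct allyl–allyl coupling without CO, reaction through the anti π-allyl (wrong C4=C5 geometry), ionisation of the allylic lactone C6–O bond or of the remaining allylic acetate, and ring strain. The fallback uses known reaction types, sets out from 9 and comes back at 17. Zinc Barbier reaction of 9 with 3-methylidene-5-nitropentanal F4 (to be prepared separately) gives (4R,5R)-5-[3-acetoxy-2-(acetoxymethyl)prop-1-en-1-yl]-4-[(1S)-1-hydroxy-3-methylidene-5-nitropentyl]-3-methylideneoxolan-2-one F5. Acetylation gives its C8 acetate F6. A high-dilution Tsuji–Trost closure (Pd(PPh3)4, DBU, THF) joins the nitronate carbon to the allyl terminus and gives the 2-nitro ten-membered ring F7 as a mixture at C2. A Nef reaction with buffered aqueous TiCl3 then unmasks the C2 ketone to give 17.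

Step 3 (new bromolactonisation). Risks are low enantioselectivity, bromination at the other alkene, and amine-induced racemisation of 9 through its γ-proton. The fallback is known chemistry, sets out from 3 and comes back at 9. Amino-alcohol-catalysed vinylzinc addition (Zn(CH=CH2)2, (−)-MIB, toluene, 0 °C) to 3 gives (4S)-2-(acetoxymethyl)-4-hydroxyhexa-2,5-dien-1-yl acetate F2. DCC/DMAP esterification with acid 4 gives (3S)-6-acetoxy-5-(acetoxymethyl)hexa-1,4-dien-3-yl 2-(bromomethyl)prop-2-enoate F3. Ring-closing metathesis with second-generation Hoveyda–Grubbs catalyst closes the butenolide and gives 9.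

Step 2 (vinylogous Wittig with a free acid). Risks are E/Z mixtures and Diels–Alder dimerisation of the diene acid. The fallback sets out from 3 and comes back at 7. Takai iodo-olefination (CHI3, CrCl2, THF, 0 °C) of 3 gives the E iodide 2-[(2E)-3-iodoprop-2-en-1-ylidene]propane-1,3-diyl diacetate F1. Stille coupling of F1 with 2-(tributylstannyl)prop-2-enoic acid (Pd(PPh3)4, CuI, DMF, 20 °C) gives 7.

**Further compounds**
F1 | step 2 | 2-[(2E)-3-iodoprop-2-en-1-ylidene]propane-1,3-diyl diacetate | CC(=O)OCC(COC(C)=O)=C/C=C/I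
F2 | step 3 | (4S)-2-(acetoxymethyl)-4-hydroxyhexa-2,5-dien-1-yl acetate | CC(=O)OCC(COC(C)=O)=C[C@H](C=C)O
F3 | step 3 | (3S)-6-acetoxy-5-(acetoxymethyl)hexa-1,4-dien-3-yl 2-(bromomethyl)prop-2-enoate | CC(=O)OCC(COC(C)=O)=C[C@H](C=C)OC(=O)C(=C)CBr
F4 | step 8 | 3-methylidene-5-nitropentanal | O=CCC(=C)CC[N+](=O)[O-]
F5 | step 8 | (4R,5R)-5-[3-acetoxy-2-(acetoxymethyl)prop-1-en-1-yl]-4-[(1S)-1-hydroxy-3-methylidene-5-nitropentyl]-3-methylideneoxolan-2-one | CC(=O)OCC(COC(C)=O)=C[C@H]1OC(=O)C(=C)[C@@H]1[C@@H](O)CC(=C)CC[N+](=O)[O-]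
F6 | step 8 | (1S)-1-{(2R,3R)-2-[3-acetoxy-2-(acetoxymethyl)prop-1-en-1-yl]-4-methylidene-5-oxooxolan-3-yl}-3-methylidene-5-nitropentyl acetate | CC(=O)OCC(COC(C)=O)=C[C@H]1OC(=O)C(=C)[C@@H]1[C@@H](OC(C)=O)CC(=C)CC[N+](=O)[O-]
F7 | step 8 | (6R,7R,8S)-8,15-diacetoxy-2-nitrogermacra-4,10(14),11(13)-trien-12,6-olide, mixture at C2 | C=C1CC([N+](=O)[O-])C/C(COC(C)=O)=C/[C@H]2OC(=O)C(=C)[C@@H]2[C@@H](OC(C)=O)C1
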